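Retrosynthetic cuts, in order: C12–C13 (butenolide), C8=C17, the C19/C20 oxidation pattern back to a C19(=O)–O–C20 lactone, C3–C4 (ring A), C4–C5 (key bond), then C10–C1 and C11–C12, which leaves an aromatic ring B.
Enabling feature: in the trans-decalin, C20 (on C10) and C19 (on C4) are both axial on the same face of ring A and sit 1,3 across C5. C4–C19–O–C20–C10–C5 is therefore an unstrained six-membered ring, and an oxygen link from C20 can carry C19, C4 and C18 onto C5.
Forward order of rings: ring B (Birch reduction–alkylation of a benzamide), then a temporary oxane ring (radical closure C4–C5), then ring A (lactone enolate closes C3–C4), then reductive opening of the tether, then the butenolide joined at C12.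
Stereochemistry: C10 comes from the pyrrolidine auxiliary and C5 from C10 through the tether. C4 comes from the bridged lactone, which can only be alkylated on the face holding the C1–C3 chain. C9 is set by equilibration next to the C8 ketone once the decalin is rigid.

Key step: step 6

Atom labels follow labdane numbering: ring A = C1–C5 and C10; ring B = C5–C10; C11–C12 chain on C9; C13–C16 butenolide; C17 methylene on C8; C18 methyl and C19 CH2OAc on C4; C20 CHO on C10. The target is (4R,5R,9R,10R). TIPS = triisopropylsilyl, TES = triethylsilyl.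
Assumption: enolate 9 from the (S)-auxiliary is taken to accept the alkyl bromide on the face that gives (S)-C10 as drawn in 10. If the facial sense is the opposite, the equally available (R)-2-(methoxymethyl)pyrrolidine is used and nothing else changes.

Step 1
Reactants: 1 3-methoxy-2-methylbenzoic acid; 2 (S)-2-(methoxymethyl)pyrrolidine
Product: 4 (S)-1-(3-methoxy-2-methylbenzoyl)-2-(methoxymethyl)pyrrolidine, via acid chloride 3 (not isolated)
Conditions: (COCl)2, DMF (cat.), CH2Cl2, 0 °C → rt; then 2, Et3N, CH2Cl2, 0 °C
Reagents that add atoms: oxalyl chloride, O=C(Cl)C(=O)Cl (chlorine of 3 only)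
Why: N-acylation of a secondary amine by an acid chloride is routine and does not touch the auxiliary stereocentre.

Step 2
Reactants: 4 (S)-1-(3-methoxy-2-methylbenzoyl)-2-(methoxymethyl)pyrrolidine; 5 (triisopropylsiloxy)methyl chloride
Product: 7 amide 4 carrying CH2CH2OTIPS (C11–C12) in place of the aryl methyl group, via benzylic lithium compound 6 (not isolated)
Conditions: LiN(i-Pr)2, THF, −78 °C; then 5, −78 → −20 °C
Reagents that add atoms: lithium diisopropylamide, [Li+].CC(C)[N-]C(C)C (lithium of 6 only)
Why: Lateral lithiation of a tertiary o-toluamide followed by SN2 alkylation with an α-chloro ether adds C12 already bearing a silyl ether, which unlike a benzyl ether survives the dissolving metal of step 3.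

Step 3
Reactants: 7 2-(2-TIPS-oxyethyl)-3-methoxybenzamide of 2; 8 benzyl 3-bromopropyl ether
Product: 10 ring B diene amide (1-(3-benzyloxypropyl)-3-methoxy-2-(2-TIPS-oxyethyl)cyclohexa-2,5-diene-1-carboxamide of 2 with (S)-C10), via potassium enolate 9 (not isolated)
Conditions: K, NH3–THF, t-BuOH (1 equiv), −78 °C; piperylene; then 8, −78 °C; NH4Cl
Reagents that add atoms: potassium, [K] (counter-ion of 9 only)
Why: In this asymmetric Birch reduction–alkylation of a chiral benzamide, reduction with protonation at C7 gives amide enolate 9, whose faces are differentiated by the methoxymethylpyrrolidine, so C-alkylation sets quaternary C10; the excess metal is discharged with piperylene before 8 is added, so its benzyl ether is not cleaved.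

Step 4
Reactants: 10 ring B diene amide
Product: 11 C20 alcohol ((S)-1-(3-benzyloxypropyl)-3-methoxy-2-(2-TIPS-oxyethyl)cyclohexa-2,5-dien-1-yl)methanol
Conditions: LiH2NBH3 (from BH3·NH3 and LiN(i-Pr)2), THF, 0 → 23 °C; aq NaOH
Reagents that add atoms: none
Why: Lithium amidotrihydroborate reduces tertiary amides, α-quaternary ones included, to primary alcohols with C–N cleavage and leaves alkenes, enol ether, silyl ether and benzyl ether alone, whereas a primary halide on the C1–C3 chain would be at risk, so C3 is carried as its benzyl ether.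

Step 5
Reactants: 11 C20 alcohol; 12 ethyl 1-propenyl ether
Product: 14 ring B diene bromoacetal (C20–O–CH(OEt)–CHBr–CH3; mixture at the acetal and bromide carbons), via 1,2-dibromo-1-ethoxypropane 13 (not isolated)
Conditions: 12, Br2, CH2Cl2, −78 °C; then 11, i-Pr2NEt, −78 → 0 °C
Reagents that add atoms: bromine, BrBr
Why: This is Ueno–Stork acetal formation run through the preformed α-bromo ether, so no electrophilic bromine meets the electron-rich C8=C9 enol ether, the amine removes HBr, and the two new centres need no control because both are erased later.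

Step 6
Reactants: 14 ring B diene bromoacetal
Product: 15 cis-fused oxane acetal (C4 bonded to C5 cis to C20; H5 trans to C20; mixture at C4 and at the acetal carbon)
Conditions: Bu3SnH and AIBN added over 8 h to 14 (0.005 M), benzene, 80 °C
Reagents that add atoms: none
Why: Bu3Sn• abstracts bromine from C4, the secondary alkyl radical adds to C5 of the C5=C6 double bond, and the C6 radical takes hydrogen from Bu3SnH to carry the chain. The closest known reaction type is the Ueno–Stork haloacetal radical cyclisation in its six-ring version, from a homoallylic alcohol onto a cyclohexene. The single ring closed is the oxane C4–C19–O–C20–C10–C5, formed in the 6-exo-trig mode through a chair-like transition state. C5 is controlled by C10, because the three-atom link from C20 cannot reach the far face of ring B, so C4 bonds cis to C20 and H5 ends trans to C20; C4 and the acetal carbon form as mixtures that are erased in steps 8 and 12. The step needs C5 to win over C9 (the other 6-exo terminus) and over C6 (7-endo); C9 is the fully substituted carbon of an electron-rich enol ether and a poor partner for a nucleophilic alkyl radical, and endo attack is slower. High dilution and slow stannane addition keep premature reduction of the C4 radical, and hydrogen abstraction from the doubly allylic C7H2 of a second molecule, below the rate of ring closure.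

Step 7
Reactants: 15 cis-fused oxane acetal
Product: 16 C8 keto lactol (mixture at C4, C9 and the lactol carbon)
Conditions: AcOH–THF–H2O (3:1:1), 45 °C
Reagents that add atoms: water, O
Why: Mild acid hydrolysis cleaves the methyl enol ether and the 2-alkoxyoxane acetal under the conditions used for tetrahydropyranyl ethers while the primary TIPS and benzyl ethers hold; C9 forms as a mixture and is left so, because ring B can still flip at this stage.

Step 8
Reactants: 16 C8 keto lactol
Product: 17 keto δ-lactone (C19 carbonyl; mixture at C4 and C9)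
Conditions: Dess–Martin periodinane, CH2Cl2, rt
Reagents that add atoms: none
Why: Dess–Martin oxidation of a lactol to the lactone meets no other oxidisable group in 16.

Step 9
Reactants: 17 keto δ-lactone
Product: 18 C8 ethylene ketal lactone
Conditions: (Me3SiOCH2)2, Me3SiOTf (cat.), CH2Cl2, −78 → −20 °C
Reagents that add atoms: 1,2-bis(trimethylsiloxy)ethane, C[Si](C)(C)OCCO[Si](C)(C)C
Why: Noyori ketalisation masks the hindered ketone under aprotic, silyl-ether-safe conditions, so that in step 12 the lactone is the only enolisable carbonyl.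

Step 10
Reactants: 18 C8 ethylene ketal lactone
Product: 19 C3 alcohol
Conditions: H2 (1 atm), 10% Pd/C, EtOAc, rt
Reagents that add atoms: none
Why: Benzyl ether hydrogenolysis is run at the one stage of the route where the molecule holds no alkene.

Step 11
Reactants: 19 C3 alcohol
Product: 20 C3 iodide
Conditions: I2, PPh3, imidazole, CH2Cl2, 0 °C
Reagents that add atoms: iodine, II
Why: Appel-type (Garegg–Samuelsson) iodination of an unhindered primary alcohol proceeds under imidazole buffering that spares ketal, lactone and silyl ether.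

Step 12
Reactants: 20 C3 iodide
Product: 22 tricyclic ketal lactone (trans-fused rings A and B bridged by C19(=O)–O–C20; C18 equatorial; C9 still a mixture), via lithium enolate 21 (not isolated)
Conditions: LiN(i-Pr)2, THF, −78 °C; DMPU, −78 → 0 °C
Reagents that add atoms: lithium diisopropylamide, [Li+].CC(C)[N-]C(C)C (lithium of 21 only)
Why: In this intramolecular lactone enolate alkylation (6-(enolexo)-exo-tet) the C1–C3 chain hangs axially from C10 over one face of the planar C4 enolate, so C3 can bond only there, which sets quaternary C4 with C19 still bridged to C20 and C18 equatorial and closes ring A trans to ring B.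

Step 13
Reactants: 22 tricyclic ketal lactone
Product: 24 8-oxo-19,20-olide with the C9 chain equatorial (H9 anti to C20), via C9-epimeric ketones 23 (not isolated)
Conditions: PPTS, acetone–H2O, reflux; then NaOMe (cat.), MeOH, rt
Reagents that add atoms: water, O
Why: Ketal hydrolysis followed by base equilibration through the C8 enolate sets C9 under thermodynamic control, since in the now rigid trans-decalin the side chain strongly prefers the equatorial position found in the target.

Step 14
Reactants: 24 8-oxo-19,20-olide
Product: 25 8(17)-methylene-19,20-olide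
Conditions: Ph3PCH3Br, KOt-Bu, THF, 0 °C → rt
Reagents that add atoms: methyltriphenylphosphonium bromide, C[P+](c1ccccc1)(c1ccccc1)c1ccccc1.[Br-]
Why: Wittig methylenation of 8-oxo decalins of this type is standard, takes the ketone in preference to the hindered non-enolisable lactone, and cannot erode C9 because the equatorial epimer is already the stable one.

Step 15
Reactants: 25 8(17)-methylene-19,20-olide
Product: 26 C12 alcohol
Conditions: n-Bu4NF, THF, 0 °C → rt
Reagents that add atoms: none
Why: Fluoride cleavage of a primary TIPS ether leaves the alkene and the lactone untouched.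

Step 16
Reactants: 26 C12 alcohol
Product: 27 C12 iodide
Conditions: I2, PPh3, imidazole, CH2Cl2, 0 °C
Reagents that add atoms: iodine, II
Why: Appel-type iodination is placed after methylenation (a γ-iodo ketone would cyclopropanate under base) and before the lactone is opened (a free C20 hydroxyl would compete for activated C12).

Step 17
Reactants: 27 C12 iodide
Product: 28 19,20-diol
Conditions: i-Bu2AlH (excess), CH2Cl2, −78 °C → rt; aq potassium sodium tartrate
Reagents that add atoms: none
Why: Exhaustive i-Bu2AlH reduction takes the lactone to the diol and releases the tether, while a primary alkyl iodide and an unactivated alkene are inert to this hydride.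

Step 18
Reactants: 28 19,20-diol
Product: 29 19-monoacetate
Conditions: AcCl (1.05 equiv), 2,4,6-collidine, CH2Cl2, −78 °C
Reagents that add atoms: acetyl chloride, CC(=O)Cl
Why: This is sterically controlled monoacylation at low temperature, in which C19–OH (flanked by CH3, CH2 and CH) should react ahead of C20–OH, which is axial to both rings and flanked by C1, C5 and the branched C9; the hindered base does not quaternise with the iodide.

Step 19
Reactants: 29 19-monoacetate
Product: 30 19-acetate 20-TES ether
Conditions: Et3SiOTf, 2,6-lutidine, CH2Cl2, −78 → 0 °C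
Reagents that add atoms: triethylsilyl triflate, CC[Si](CC)(CC)OS(=O)(=O)C(F)(F)F
Why: Silyl triflate silylation covers even a neopentyl hydroxyl and prevents C20–O from displacing the C12 iodide (six-membered ether formation) under the basic conditions of step 21.

Step 20
Reactants: 31 α-bromo-γ-butyrolactone; 32 thiophenol
Product: 33 3-(phenylthio)dihydrofuran-2(3H)-one (racemic)
Conditions: Et3N, CH2Cl2, 0 °C → rt
Reagents that add atoms: none
Why: SN2 displacement of an α-bromo lactone by thiolate is fast and clean.

Step 21
Reactants: 30 19-acetate 20-TES ether; 33 3-(phenylthio)dihydrofuran-2(3H)-one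
Product: 36 C13 phenylthio lactone with free C20 hydroxyl (mixture at C13), via potassium enolate 34 (not isolated), via silyl-protected sulfide 35 (not isolated)
Conditions: 33, KN(SiMe3)2, THF–DMPU, −78 → 0 °C; then 30, rt; then 1 M HCl, rt
Reagents that add atoms: potassium bis(trimethylsilyl)amide, [K+].C[Si](C)(C)[N-][Si](C)(C)C (potassium of 34 only)
Why: Alkylation of the sulfur-stabilised lactone enolate with a primary iodide is the standard entry to α-alkyl butenolides, the neopentyl acetate cannot be acylated productively by a fully substituted enolate, the acidic quench removes the TES group, and the C13 centre is destroyed in step 22.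

Step 22
Reactants: 36 C13 phenylthio lactone
Product: 38 butenolide with C19 acetate and C20 alcohol, via sulfoxide 37 (not isolated)
Conditions: mCPBA (1.0 equiv), CH2Cl2, −78 → 0 °C; then toluene, 110 °C
Reagents that add atoms: 3-chloroperoxybenzoic acid, O=C(OO)c1cccc(Cl)c1 (oxygen of 37 only)
Why: Sulfide oxidation far outruns epoxidation of the 1,1-disubstituted alkene at low temperature, and thermal syn-elimination of α-alkyl-α-sulfinyl butyrolactones is known to deliver the endocyclic C13=C14 butenolide.

Step 23
Reactants: 38 butenolide with C19 acetate and C20 alcohol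
Product: 39 target (4R,5R,9R,10R)-19-acetoxy-20-oxolabda-8(17),13-dien-16,15-olide
Conditions: Dess–Martin periodinane, CH2Cl2, rt
Reagents that add atoms: none
Why: Dess–Martin oxidation of the neopentyl C20 alcohol gives a non-enolisable aldehyde and tolerates acetate, exocyclic alkene and butenolide.

Compound list
1 | 3-methoxy-2-methylbenzoic acid | COc1cccc(C(=O)O)c1C | starting material
2 | (S)-2-(methoxymethyl)pyrrolidine | COC[C@@H]1CCCN1 | starting material
3 | 3-methoxy-2-methylbenzoyl chloride | COc1cccc(C(=O)Cl)c1C | intermediate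
4 | (S)-1-(3-methoxy-2-methylbenzoyl)-2-(methoxymethyl)pyrrolidine | COC[C@@H]1CCCN1C(=O)c1cccc(OC)c1C | intermediate
5 | (triisopropylsiloxy)methyl chloride | ClCO[Si](C(C)C)(C(C)C)C(C)C | starting material
6 | benzylic lithium compound of 4 (Li on the former aryl methyl, C11) | COC[C@@H]1CCCN1C(=O)c1cccc(OC)c1C[Li] | intermediate
7 | (S)-1-[3-methoxy-2-(2-triisopropylsiloxyethyl)benzoyl]-2-(methoxymethyl)pyrrolidine | COC[C@@H]1CCCN1C(=O)c1cccc(OC)c1CCO[Si](C(C)C)(C(C)C)C(C)C | intermediate
8 | benzyl 3-bromopropyl ether | BrCCCOCc1ccccc1 | starting material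
9 | potassium amide enolate of the 1,4-dihydrobenzamide (exocyclic C10=C20 enolate) | COC[C@@H]1CCCN1C([O-])=C1C=CCC(OC)=C1CCO[Si](C(C)C)(C(C)C)C(C)C.[K+] | intermediate
10 | ring B diene amide, (S) at quaternary C10, (S) in the auxiliary | COC1=C(CCO[Si](C(C)C)(C(C)C)C(C)C)[C@@](CCCOCc2ccccc2)(C(=O)N2CCC[C@H]2COC)C=CC1 | intermediate
11 | C20 alcohol, (S) at C10 | COC1=C(CCO[Si](C(C)C)(C(C)C)C(C)C)[C@@](CCCOCc2ccccc2)(CO)C=CC1 | intermediate
12 | ethyl 1-propenyl ether (E/Z mixture) | CCOC=CC | starting material
13 | 1,2-dibromo-1-ethoxypropane | CCOC(Br)C(C)Br | intermediate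
14 | ring B diene bromoacetal, (S) at C10, mixture at the acetal and bromide carbons | COC1=C(CCO[Si](C(C)C)(C(C)C)C(C)C)[C@@](CCCOCc2ccccc2)(COC(OCC)C(C)Br)C=CC1 | intermediate
15 | cis-fused oxane acetal, C4 on C5 cis to C20, H5 trans to C20, mixture at C4 and the acetal carbon | COC1=C(CCO[Si](C(C)C)(C(C)C)C(C)C)[C@@]2(CCCOCc3ccccc3)COC(OCC)C(C)[C@H]2CC1 | intermediate
16 | C8 keto lactol, mixture at C4, C9 and the lactol carbon | O=C1C(CCO[Si](C(C)C)(C(C)C)C(C)C)[C@@]2(CCCOCc3ccccc3)COC(O)C(C)[C@H]2CC1 | intermediate
17 | C8 keto δ-lactone (C19 carbonyl), mixture at C4 and C9 | O=C1C(CCO[Si](C(C)C)(C(C)C)C(C)C)[C@@]2(CCCOCc3ccccc3)COC(=O)C(C)[C@H]2CC1 | intermediate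
18 | C8 ethylene ketal of 17 | C1COC2(O1)C(CCO[Si](C(C)C)(C(C)C)C(C)C)[C@@]3(CCCOCc4ccccc4)COC(=O)C(C)[C@H]3CC2 | intermediate
19 | C3 alcohol | C1COC2(O1)C(CCO[Si](C(C)C)(C(C)C)C(C)C)[C@@]3(CCCO)COC(=O)C(C)[C@H]3CC2 | intermediate
20 | C3 iodide | C1COC2(O1)C(CCO[Si](C(C)C)(C(C)C)C(C)C)[C@@]3(CCCI)COC(=O)C(C)[C@H]3CC2 | intermediate
21 | lithium lactone enolate (C4=C19) | C1COC2(O1)C(CCO[Si](C(C)C)(C(C)C)C(C)C)[C@@]3(CCCI)COC([O-])=C(C)[C@H]3CC2.[Li+] | intermediate
22 | tricyclic ketal lactone, trans A/B, 19,20-lactone bridge opposite to H5, C18 equatorial, C9 mixture | C1COC2(O1)CC[C@@H]3[C@](C)(C(=O)OC4)CCC[C@@]34C2CCO[Si](C(C)C)(C(C)C)C(C)C | intermediate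
23 | 8-oxo-19,20-olide, C9 epimer mixture | O=C1CC[C@@H]2[C@](C)(C(=O)OC3)CCC[C@@]23C1CCO[Si](C(C)C)(C(C)C)C(C)C | intermediate
24 | 8-oxo-19,20-olide, C9 chain equatorial | O=C1CC[C@@H]2[C@](C)(C(=O)OC3)CCC[C@@]23[C@@H]1CCO[Si](C(C)C)(C(C)C)C(C)C | intermediate
25 | 8(17)-methylene-19,20-olide, C12 TIPS ether | C=C1CC[C@@H]2[C@](C)(C(=O)OC3)CCC[C@@]23[C@@H]1CCO[Si](C(C)C)(C(C)C)C(C)C | intermediate
26 | 8(17)-methylene-19,20-olide, C12 alcohol | C=C1CC[C@@H]2[C@](C)(C(=O)OC3)CCC[C@@]23[C@@H]1CCO | intermediate
27 | 8(17)-methylene-19,20-olide, C12 iodide | C=C1CC[C@@H]2[C@](C)(C(=O)OC3)CCC[C@@]23[C@@H]1CCI | intermediate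
28 | 19,20-diol, C12 iodide | C=C1CC[C@@H]2[C@](C)(CO)CCC[C@@]2(CO)[C@@H]1CCI | intermediate
29 | 19-acetate 20-alcohol, C12 iodide | C=C1CC[C@@H]2[C@](C)(COC(C)=O)CCC[C@@]2(CO)[C@@H]1CCI | intermediate
30 | 19-acetate 20-TES ether, C12 iodide | C=C1CC[C@@H]2[C@](C)(COC(C)=O)CCC[C@@]2(CO[Si](CC)(CC)CC)[C@@H]1CCI | intermediate
31 | α-bromo-γ-butyrolactone (racemic) | O=C1OCCC1Br | starting material
32 | thiophenol | Sc1ccccc1 | starting material
33 | 3-(phenylthio)dihydrofuran-2(3H)-one (racemic) | O=C1OCCC1Sc1ccccc1 | intermediate
34 | potassium enolate of 33 | [K+].[O-]C1=C(Sc2ccccc2)CCO1 | intermediate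
35 | C13 phenylthio lactone, 19-acetate 20-TES ether, mixture at C13 | C=C1CC[C@@H]2[C@](C)(COC(C)=O)CCC[C@@]2(CO[Si](CC)(CC)CC)[C@@H]1CCC1(Sc2ccccc2)CCOC1=O | intermediate
36 | C13 phenylthio lactone, 19-acetate 20-alcohol, mixture at C13 | C=C1CC[C@@H]2[C@](C)(COC(C)=O)CCC[C@@]2(CO)[C@@H]1CCC1(Sc2ccccc2)CCOC1=O | intermediate
37 | C13 phenylsulfinyl lactone, mixture at C13 and sulfur | C=C1CC[C@@H]2[C@](C)(COC(C)=O)CCC[C@@]2(CO)[C@@H]1CCC1(S(=O)c2ccccc2)CCOC1=O | intermediate
38 | 19-acetoxy-20-hydroxylabda-8(17),13-dien-16,15-olide (ent series) | C=C1CC[C@@H]2[C@](C)(COC(C)=O)CCC[C@@]2(CO)[C@@H]1CCC1=CCOC1=O | intermediate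
39 | (4R,5R,9R,10R)-19-acetoxy-20-oxolabda-8(17),13-dien-16,15-olide, CNP0109410.1 | C=C1CC[C@@H]2[C@](C)(COC(C)=O)CCC[C@@]2(C=O)[C@@H]1CCC1=CCOC1=O | target

Total step count: 23. Longest linear sequence: 22 (steps 1–19 and 21–23; step 20 is a one-step side branch).

Steps most likely to fail

Step 6. The six-ring closure may be too slow. The C4 radical is then reduced before it cyclises, or hydrogen is pulled from the doubly allylic C7H2, after which ring B aromatises with loss of a C10 substituent. The fallback removes the second double bond of ring B before the radical step, and the bond formed stays the same. Setting out from 10, exchange of the enol ether with ethylene glycol (PPTS, CH2Cl2) would give the C8 dioxolane amide F1. LiH2NBH3 would then give the ketal alcohol F2, α-bromo ether 13 with i-Pr2NEt the ketal bromoacetal F3, and Bu3SnH/AIBN the ketal oxane acetal F4. In F3, C5=C6 is the only alkene, so C9 cannot compete and no doubly allylic hydrogen is present. AcOH–THF–H2O then cleaves the ketal and the acetal together, and the route is rejoined at 16.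

Step 18. Site selection between two neopentyl primary hydroxyls may be poor, or the acetyl group may drift between them. The fallback is a relay through a much bulkier acyl group in place of direct acetylation. Setting out from 28, pivaloyl chloride (2,4,6-collidine, DMAP cat., CH2Cl2, 0 °C) should mark the more open position as the 19-pivalate F5. Et3SiOTf/2,6-lutidine covers C20 to give the 19-pivalate 20-TES ether F6. i-Bu2AlH at −78 °C removes the pivalate to give the 19-alcohol 20-TES ether F7. Unconstrained acetylation (Ac2O, Et3N, DMAP) then rejoins the route at 30.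

Step 4. The carbonyl lies buried between quaternary C10 and the pyrrolidine. It may resist hydride delivery, or the tetrahedral intermediate may collapse with C–O loss towards the tertiary amine. The fallback stops at the aldehyde level by a different activation of the amide. Setting out from 10, Cp2Zr(H)Cl (THF, rt) forms a zirconated hemiaminal that hydrolyses on work-up to the C20 aldehyde F8. NaBH4 in MeOH at 0 °C then rejoins the route at 11.

Further compounds
F1 | step 6 | C8 dioxolane amide (C5=C6 retained, C9 mixture) | C1COC2(O1)C(CCO[Si](C(C)C)(C(C)C)C(C)C)[C@@](CCCOCc3ccccc3)(C(=O)N3CCC[C@H]3COC)C=CC2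
F2 | step 6 | ketal alcohol | C1COC2(O1)C(CCO[Si](C(C)C)(C(C)C)C(C)C)[C@@](CCCOCc3ccccc3)(CO)C=CC2
F3 | step 6 | ketal bromoacetal | C1COC2(O1)C(CCO[Si](C(C)C)(C(C)C)C(C)C)[C@@](CCCOCc3ccccc3)(COC(OCC)C(C)Br)C=CC2
F4 | step 6 | ketal oxane acetal (C4 on C5 cis to C20) | C1COC2(O1)C(CCO[Si](C(C)C)(C(C)C)C(C)C)[C@@]3(CCCOCc4ccccc4)COC(OCC)C(C)[C@H]3CC2
F5 | step 18 | 19-pivalate 20-alcohol, C12 iodide | C=C1CC[C@@H]2[C@](C)(COC(=O)C(C)(C)C)CCC[C@@]2(CO)[C@@H]1CCI
F6 | step 18 | 19-pivalate 20-TES ether, C12 iodide | C=C1CC[C@@H]2[C@](C)(COC(=O)C(C)(C)C)CCC[C@@]2(CO[Si](CC)(CC)CC)[C@@H]1CCI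
F7 | step 18 | 19-alcohol 20-TES ether, C12 iodide | C=C1CC[C@@H]2[C@](C)(CO)CCC[C@@]2(CO[Si](CC)(CC)CC)[C@@H]1CCI
F8 | step 4 | C20 aldehyde of the ring B diene | COC1=C(CCO[Si](C(C)C)(C(C)C)C(C)C)[C@@](CCCOCc2ccccc2)(C=O)C=CC1
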